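**Plan**

- Retrosynthesis: the five benzyl ethers and the C4 ketone (as its carbinol) are taken back first. Ring C of the flavanone is then opened at the aryl–oxygen bond O1–C8a, giving an acyclic (1S,3S)-1-(2-bromoaryl)-3-arylpropane-1,3-diol.
- Enabling feature: O1 links the C2 stereocentre to C8a of ring A. Ring C can therefore be closed by arylating a preformed (S)-benzylic carbinol with a ring-A bromide, without ever making or breaking the labile benzylic C2–O1 bond.
- Further cuts: C3–C4 (aldol of an aryl methyl ketone with 2,4-bis(benzyloxy)-6-bromobenzaldehyde), the diaryl ether O–C4' (SNAr of tri-O-benzylkaempferol on 4'-fluoroacetophenone), and the kaempferol pyranone (chalcone, flavone, C3 hydroxylation).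
- Forward order: kaempferol pyranone ring, then the biflavonoid ether, then the three-carbon chain, then ring C of the flavanone last; C4 oxidation and debenzylation finish.
- Stereochemistry: C2 (S) comes from Noyori transfer hydrogenation with the (S,S)-TsDPEN ruthenium catalyst and is carried with retention. The C4 carbinol is set anti by a directed reduction only so that intermediates are single diastereomers, and is later oxidised away.

Key step: step 12

Remark: diketone 16 is written as its diketo tautomer although it should be largely enolised; the C4 carbinol configuration is a spectator.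
Abbreviation: "TBK-oxy" = {5,7-bis(benzyloxy)-2-[4-(benzyloxy)phenyl]-4-oxo-4H-chromen-3-yl}oxy, the tri-O-benzylkaempferol-3-yloxy group.

**Route**

Step 1
Reactants: 1 2,4,6-trihydroxyacetophenone
Product: 2 1-[2,4-bis(benzyloxy)-6-hydroxyphenyl]ethan-1-one
Conditions: BnBr (2.1 equiv), K2CO3, DMF, rt
Reagents that add atoms: benzyl bromide, BrCc1ccccc1
Why: Williamson etherification in which the hydroxyl hydrogen-bonded to the acetyl carbonyl is the least nucleophilic and should stay free when two equivalents of bromide are used.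

Step 2
Reactants: 2 1-[2,4-bis(benzyloxy)-6-hydroxyphenyl]ethan-1-one; 3 4-(benzyloxy)benzaldehyde
Product: 4 (E)-1-[2,4-bis(benzyloxy)-6-hydroxyphenyl]-3-[4-(benzyloxy)phenyl]prop-2-en-1-one
Conditions: KOH, EtOH/THF, rt
Reagents that add atoms: none
Why: Claisen–Schmidt condensation of a methyl ketone with a non-enolisable aldehyde, the E-enone arising by E1cB dehydration of the aldol.

Step 3
Reactants: 4 (E)-1-[2,4-bis(benzyloxy)-6-hydroxyphenyl]-3-[4-(benzyloxy)phenyl]prop-2-en-1-one
Product: 5 5,7-bis(benzyloxy)-2-[4-(benzyloxy)phenyl]-4H-chromen-4-one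
Conditions: I2 (10 mol%), DMSO, 130 °C
Reagents that add atoms: none
Why: iodine-catalysed oxidative cyclisation of a 2'-hydroxychalcone (oxa-Michael closure, α-iodination and loss of HI, with DMSO as terminal oxidant), which closes the pyranone ring and tolerates benzyl ethers.

Step 4
Reactants: 5 5,7-bis(benzyloxy)-2-[4-(benzyloxy)phenyl]-4H-chromen-4-one
Product: 7 5,7-bis(benzyloxy)-2-[4-(benzyloxy)phenyl]-3-hydroxy-4H-chromen-4-one (5,7,4'-tri-O-benzylkaempferol), via racemic flavone 2,3-epoxide 6 (not isolated)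
Conditions: DMDO, acetone/CH2Cl2, 0 °C; then p-TsOH (cat.), CH2Cl2, rt
Reagents that add atoms: dimethyldioxirane, CC1(C)OO1
Why: dioxirane epoxidation of the flavone C2=C3 bond followed by acid-catalysed opening and tautomerisation to the 3-hydroxyflavone, used because the Algar–Flynn–Oyamada alternative tends to give aurones from 6'-alkoxychalcones.

Step 5
Reactants: 7 5,7,4'-tri-O-benzylkaempferol; 8 4'-fluoroacetophenone
Product: 9 3-(4-acetylphenoxy)-5,7-bis(benzyloxy)-2-[4-(benzyloxy)phenyl]-4H-chromen-4-one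
Conditions: Cs2CO3, DMSO, 100 °C, Ar
Reagents that add atoms: none
Why: nucleophilic aromatic substitution (addition–elimination) of the flavonol 3-oxide, the only acidic hydroxyl in 7, on a fluoroarene activated by the para acetyl group.

Step 6
Reactants: 10 5-bromoresorcinol
Product: 11 1,3-bis(benzyloxy)-5-bromobenzene
Conditions: BnBr (2.2 equiv), K2CO3, acetone, reflux
Reagents that add atoms: benzyl bromide, BrCc1ccccc1
Why: Williamson etherification of both phenols.

Step 7
Reactants: 11 1,3-bis(benzyloxy)-5-bromobenzene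
Product: 13 2,4-bis(benzyloxy)-6-bromobenzaldehyde, via aryl iminium chloride 12 (not isolated)
Conditions: POCl3, DMF, 0 to 80 °C; then H2O, 0 °C
Reagents that add atoms: N,N-dimethylformamide, CN(C)C=O; water, O
Why: Vilsmeier–Haack formylation, which on 1-bromo-3,5-dialkoxybenzenes goes para to one ether and ortho to the other at the carbon next to bromine rather than between the two ethers, and which leaves benzyl ethers intact.

Step 8
Reactants: 9 3-(4-acetylphenoxy)-5,7-bis(benzyloxy)-2-[4-(benzyloxy)phenyl]-4H-chromen-4-one; 13 2,4-bis(benzyloxy)-6-bromobenzaldehyde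
Product: 15 racemic 3-[2,4-bis(benzyloxy)-6-bromophenyl]-3-hydroxy-1-[4-(TBK-oxy)phenyl]propan-1-one, via lithium enolate 14 (not isolated)
Conditions: LiN(SiMe3)2, THF, −78 °C; then 13, −78 °C; AcOH quench at −78 °C
Reagents that add atoms: none
Why: directed aldol addition of a preformed lithium enolate to a non-enolisable aldehyde, quenched cold to prevent retro-aldol and dehydration; the new carbinol centre is racemic and is erased in step 9.

Step 9
Reactants: 15 racemic 3-[2,4-bis(benzyloxy)-6-bromophenyl]-3-hydroxy-1-[4-(TBK-oxy)phenyl]propan-1-one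
Product: 16 1-[2,4-bis(benzyloxy)-6-bromophenyl]-3-[4-(TBK-oxy)phenyl]propane-1,3-dione
Conditions: IBX, EtOAc, 75 °C
Reagents that add atoms: none
Why: IBX oxidation of a β-hydroxy ketone to the 1,3-diketone, a reagent choice that should stop at the diketone without the over-oxidation to a tricarbonyl that excess Dess–Martin periodinane can cause.

Step 10
Reactants: 16 1-[2,4-bis(benzyloxy)-6-bromophenyl]-3-[4-(TBK-oxy)phenyl]propane-1,3-dione
Product: 17 (3S)-1-[2,4-bis(benzyloxy)-6-bromophenyl]-3-hydroxy-3-[4-(TBK-oxy)phenyl]propan-1-one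
Conditions: RuCl(p-cymene)[(S,S)-TsDPEN] (2 mol%), HCO2H/Et3N (5:2), CH2Cl2, 30 °C
Reagents that add atoms: none
Why: Noyori asymmetric transfer hydrogenation, in which the ruthenium hydride of the (S,S)-ligand should reduce only the planar 4-aryloxyphenyl carbonyl through the six-membered outer-sphere transition state that gives (S)-carbinols from aryl ketones, while the ring-A carbonyl, twisted between Br and OBn, is too hindered to react.

Step 11
Reactants: 17 (3S)-1-[2,4-bis(benzyloxy)-6-bromophenyl]-3-hydroxy-3-[4-(TBK-oxy)phenyl]propan-1-one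
Product: 18 (1S,3S)-1-[2,4-bis(benzyloxy)-6-bromophenyl]-3-[4-(TBK-oxy)phenyl]propane-1,3-diol
Conditions: Me4NBH(OAc)3, MeCN/AcOH, −30 to 0 °C
Reagents that add atoms: none
Why: Evans–Saksena hydroxyl-directed reduction, in which the C3 hydroxyl binds boron and hydride is delivered intramolecularly through a chair-like six-membered transition state, which should give the 1,3-anti diol and so set C1 as S.

Step 12
Reactants: 18 (1S,3S)-1-[2,4-bis(benzyloxy)-6-bromophenyl]-3-[4-(TBK-oxy)phenyl]propane-1,3-diol
Product: 19 (2S,4S)-5,7-bis(benzyloxy)-2-[4-(TBK-oxy)phenyl]-3,4-dihydro-2H-chromen-4-ol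
Conditions: CuI (10 mol%), 3,4,7,8-tetramethyl-1,10-phenanthroline (20 mol%), Cs2CO3, toluene, 110 °C, Ar
Reagents that add atoms: none
Why: Cs2CO3 deprotonates the unhindered C3 carbinol (the future flavanone C2–O1 unit); the phenanthroline-ligated monovalent copper alkoxide then inserts into the ortho C–Br bond of ring A to give a seven-membered trivalent copper aryl alkoxide, and C–O reductive elimination forms O1–C8a. The closest known reaction type is the copper-catalysed Ullmann-type intramolecular O-arylation of secondary alcohols with aryl bromides that gives chromans with retention at the carbinol carbon. Ring C closes in a 6-exo sense at the aromatic carbon: the carbinol oxygen bonds to C8a and bromide leaves outside the new ring. No stereocentre is created; C2 stays S because its C–O bond is never broken and the substituent priorities are unchanged, and C4 stays S for the same reason. The step needs selection between the two hydroxyls and against intermolecular coupling; the C1 hydroxyl could only close a strained four-membered ring, so geometry leaves it free, and the intramolecular six-membered closure should outrun dimerisation.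

Step 13
Reactants: 19 (2S,4S)-5,7-bis(benzyloxy)-2-[4-(TBK-oxy)phenyl]-3,4-dihydro-2H-chromen-4-ol
Product: 20 (2S)-5,7-bis(benzyloxy)-2-[4-(TBK-oxy)phenyl]-2,3-dihydro-4H-chromen-4-one
Conditions: Dess–Martin periodinane, pyridine, CH2Cl2, 0 °C to rt
Reagents that add atoms: none
Why: Dess–Martin oxidation of a secondary benzylic alcohol to the aryl ketone under buffered, non-basic conditions, which should not open the flavanone by retro-oxa-Michael reaction and so leaves C2 untouched.

Step 14
Reactants: 20 (2S)-5,7-bis(benzyloxy)-2-[4-(TBK-oxy)phenyl]-2,3-dihydro-4H-chromen-4-one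
Product: 21 (2S)-5,7-dihydroxy-2-(4-{[5,7-dihydroxy-2-(4-hydroxyphenyl)-4-oxo-4H-chromen-3-yl]oxy}phenyl)-2,3-dihydro-4H-chromen-4-one
Conditions: H2 (1 atm), Pd/C (10% palladium on carbon), THF/MeOH, rt
Reagents that add atoms: none
Why: catalytic hydrogenolysis of five aryl benzyl ethers, which at ambient pressure should spare the chelated C4 ketone, the flavonol C2=C3 bond, the diaryl ether and the cyclic C2–O1 bond, so the S centre is not touched.

**Compound list**

1 | 2,4,6-trihydroxyacetophenone | CC(=O)c1c(O)cc(O)cc1O | starting material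
2 | 1-[2,4-bis(benzyloxy)-6-hydroxyphenyl]ethan-1-one | CC(=O)c1c(O)cc(OCc2ccccc2)cc1OCc1ccccc1 | intermediate
3 | 4-(benzyloxy)benzaldehyde | O=Cc1ccc(OCc2ccccc2)cc1 | starting material
4 | (E)-1-[2,4-bis(benzyloxy)-6-hydroxyphenyl]-3-[4-(benzyloxy)phenyl]prop-2-en-1-one | O=C(/C=C/c1ccc(OCc2ccccc2)cc1)c1c(O)cc(OCc2ccccc2)cc1OCc1ccccc1 | intermediate
5 | 5,7-bis(benzyloxy)-2-[4-(benzyloxy)phenyl]-4H-chromen-4-one | O=c1cc(-c2ccc(OCc3ccccc3)cc2)oc2cc(OCc3ccccc3)cc(OCc3ccccc3)c12 | intermediate
6 | racemic 5,7-bis(benzyloxy)-2-[4-(benzyloxy)phenyl]-2,3-epoxy-2,3-dihydro-4H-chromen-4-one (cis-fused oxirane) | O=C1C2OC2(c2ccc(OCc3ccccc3)cc2)Oc2cc(OCc3ccccc3)cc(OCc3ccccc3)c21 | intermediate (not isolated)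
7 | 5,7-bis(benzyloxy)-2-[4-(benzyloxy)phenyl]-3-hydroxy-4H-chromen-4-one (5,7,4'-tri-O-benzylkaempferol) | O=c1c(O)c(-c2ccc(OCc3ccccc3)cc2)oc2cc(OCc3ccccc3)cc(OCc3ccccc3)c12 | intermediate
8 | 4'-fluoroacetophenone | CC(=O)c1ccc(F)cc1 | starting material
9 | 3-(4-acetylphenoxy)-5,7-bis(benzyloxy)-2-[4-(benzyloxy)phenyl]-4H-chromen-4-one | CC(=O)c1ccc(Oc2c(-c3ccc(OCc4ccccc4)cc3)oc3cc(OCc4ccccc4)cc(OCc4ccccc4)c3c2=O)cc1 | intermediate
10 | 5-bromoresorcinol | Oc1cc(O)cc(Br)c1 | starting material
11 | 1,3-bis(benzyloxy)-5-bromobenzene | Brc1cc(OCc2ccccc2)cc(OCc2ccccc2)c1 | intermediate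
12 | N-{[2,4-bis(benzyloxy)-6-bromophenyl]methylidene}-N-methylmethanaminium chloride | C[N+](C)=Cc1c(Br)cc(OCc2ccccc2)cc1OCc1ccccc1.[Cl-] | intermediate (not isolated)
13 | 2,4-bis(benzyloxy)-6-bromobenzaldehyde | O=Cc1c(Br)cc(OCc2ccccc2)cc1OCc1ccccc1 | intermediate
14 | lithium enolate of 9 (lithium 1-[4-(TBK-oxy)phenyl]ethen-1-olate) | [Li+].[O-]C(=C)c1ccc(Oc2c(-c3ccc(OCc4ccccc4)cc3)oc3cc(OCc4ccccc4)cc(OCc4ccccc4)c3c2=O)cc1 | intermediate (not isolated)
15 | racemic 3-[2,4-bis(benzyloxy)-6-bromophenyl]-3-hydroxy-1-[4-(TBK-oxy)phenyl]propan-1-one | O=C(CC(O)c1c(Br)cc(OCc2ccccc2)cc1OCc1ccccc1)c1ccc(Oc2c(-c3ccc(OCc4ccccc4)cc3)oc3cc(OCc4ccccc4)cc(OCc4ccccc4)c3c2=O)cc1 | intermediate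
16 | 1-[2,4-bis(benzyloxy)-6-bromophenyl]-3-[4-(TBK-oxy)phenyl]propane-1,3-dione | O=C(CC(=O)c1c(Br)cc(OCc2ccccc2)cc1OCc1ccccc1)c1ccc(Oc2c(-c3ccc(OCc4ccccc4)cc3)oc3cc(OCc4ccccc4)cc(OCc4ccccc4)c3c2=O)cc1 | intermediate
17 | (3S)-1-[2,4-bis(benzyloxy)-6-bromophenyl]-3-hydroxy-3-[4-(TBK-oxy)phenyl]propan-1-one | O[C@H](c1ccc(Oc2c(-c3ccc(OCc4ccccc4)cc3)oc3cc(OCc4ccccc4)cc(OCc4ccccc4)c3c2=O)cc1)CC(=O)c1c(Br)cc(OCc2ccccc2)cc1OCc1ccccc1 | intermediate
18 | (1S,3S)-1-[2,4-bis(benzyloxy)-6-bromophenyl]-3-[4-(TBK-oxy)phenyl]propane-1,3-diol | O[C@H](c1ccc(Oc2c(-c3ccc(OCc4ccccc4)cc3)oc3cc(OCc4ccccc4)cc(OCc4ccccc4)c3c2=O)cc1)C[C@H](O)c1c(Br)cc(OCc2ccccc2)cc1OCc1ccccc1 | intermediate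
19 | (2S,4S)-5,7-bis(benzyloxy)-2-[4-(TBK-oxy)phenyl]-3,4-dihydro-2H-chromen-4-ol | O[C@H]1C[C@@H](c2ccc(Oc3c(-c4ccc(OCc5ccccc5)cc4)oc4cc(OCc5ccccc5)cc(OCc5ccccc5)c4c3=O)cc2)Oc2cc(OCc3ccccc3)cc(OCc3ccccc3)c21 | intermediate
20 | (2S)-5,7-bis(benzyloxy)-2-[4-(TBK-oxy)phenyl]-2,3-dihydro-4H-chromen-4-one | O=C1C[C@@H](c2ccc(Oc3c(-c4ccc(OCc5ccccc5)cc4)oc4cc(OCc5ccccc5)cc(OCc5ccccc5)c4c3=O)cc2)Oc2cc(OCc3ccccc3)cc(OCc3ccccc3)c21 | intermediate
21 | (2S)-5,7-dihydroxy-2-(4-{[5,7-dihydroxy-2-(4-hydroxyphenyl)-4-oxo-4H-chromen-3-yl]oxy}phenyl)-2,3-dihydro-4H-chromen-4-one | O=C1C[C@@H](c2ccc(Oc3c(-c4ccc(O)cc4)oc4cc(O)cc(O)c4c3=O)cc2)Oc2cc(O)cc(O)c21 | target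

**Step count and risks**

Total step count: 14. Longest linear sequence: 12 steps (steps 1–5 and 8–14, from 2,4,6-trihydroxyacetophenone); steps 6–7 form the convergent ring-A branch.

Steps most likely to fail:

Step 12 (ring closure). Copper may insert only slowly into the electron-rich, ortho-substituted C–Br bond, the 1,3-diol may sequester copper, and protodebromination or dehydrogenation of the benzylic carbinols may compete. The fallback moves the same O1–C8a closure to the palladium manifold. It sets out from diol 18: Pd(OAc)2, 2-(di-tert-butylphosphino)-1,1'-binaphthyl and Cs2CO3 in toluene at 70 °C (Buchwald–Hartwig intramolecular etherification). Oxidative addition then occurs at zerovalent palladium before the alkoxide binds, so activation of the bromide no longer depends on a copper alkoxide. The C2–O bond is again untouched, and the fallback comes back to the route at 19. It makes no new compound (F0).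

Step 10 (regioselective transfer hydrogenation). The enolised diketone may chelate ruthenium and stall the catalyst, hydride may go in part to the wrong carbonyl, or the enantioselectivity may erode. The fallback avoids the diketone and sets out from aldol 15, which has a single ketone, already at the ring-B side. Transfer hydrogenation of 15 with RuCl(p-cymene)[(S,S)-TsDPEN] and HCO2H/Et3N should set C3 as S under catalyst control. This gives diol 18 together with its C1 epimer, (1R,3S)-1-[2,4-bis(benzyloxy)-6-bromophenyl]-3-[4-(TBK-oxy)phenyl]propane-1,3-diol F1. The mixture is cyclised under the conditions of step 12 to 19 together with its C4 epimer, (2S,4R)-5,7-bis(benzyloxy)-2-[4-(TBK-oxy)phenyl]-3,4-dihydro-2H-chromen-4-ol F2. Dess–Martin oxidation as in step 13 converges both epimers, and the fallback comes back to the route at 20.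

Step 5 (diaryl ether formation). The flavonol oxygen is hindered and weakly nucleophilic, so substitution on the fluoroarene may be slow, and the flavonolate may degrade at the temperature needed. The fallback replaces addition–elimination by a copper-catalysed Ullmann coupling. It sets out from 7 and uses 4'-iodoacetophenone with CuI, picolinic acid and K3PO4 in DMSO at 90 °C, a system suited to hindered phenols and electron-poor aryl iodides. It comes back to the route at 9 and makes no new compound (F0).

**Further compounds**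

F0 | step 12 | none | none
F1 | step 10 | (1R,3S)-1-[2,4-bis(benzyloxy)-6-bromophenyl]-3-[4-(TBK-oxy)phenyl]propane-1,3-diol | O[C@H](c1ccc(Oc2c(-c3ccc(OCc4ccccc4)cc3)oc3cc(OCc4ccccc4)cc(OCc4ccccc4)c3c2=O)cc1)C[C@@H](O)c1c(Br)cc(OCc2ccccc2)cc1OCc1ccccc1
F2 | step 10 | (2S,4R)-5,7-bis(benzyloxy)-2-[4-(TBK-oxy)phenyl]-3,4-dihydro-2H-chromen-4-ol | O[C@@H]1C[C@@H](c2ccc(Oc3c(-c4ccc(OCc5ccccc5)cc4)oc4cc(OCc5ccccc5)cc(OCc5ccccc5)c4c3=O)cc2)Oc2cc(OCc3ccccc3)cc(OCc3ccccc3)c21
F0 | step 5 | none | none
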